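**Strategy.** Ring A (C1, the stereocentre that bears the side chain; C2; C3=C4, with the methyl on C4; C5; C6) has its C4 methyl "para" to C1, the pattern of a Diels–Alder adduct of isoprene. The diene is not bought but built in the flask: propyne gives C3, C4 and the methyl, ethene gives the methylenes C2 and C5. One operation therefore forms C4–C5 (enyne metathesis) and C1–C2 (cycloaddition to an acryloyl oxazolidinone, which also sets C1). The acyclic chain is attached by a propyne carbocupration–conjugate addition that fixes the Z-alkene; its methyl stereocentres come from both citronellyl bromides and (S)-3-bromo-2-methylpropan-1-ol.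

Key step: step 2

Remark: chain carbons are numbered as in the name of 30; C13 (the later ketone carbon) is carried as a mixture of carbinol epimers from step 8 to step 14, and 1, 4, 5, 10, 11 and 17 are taken as commercial.

Step 1
Reactants: 1 (4S)-4-benzyl-1,3-oxazolidin-2-one
Product: 3 (4S)-3-acryloyl-4-benzyl-1,3-oxazolidin-2-one, via N-bromomagnesio oxazolidinone 2 (not isolated)
Conditions: MeMgBr, THF, 0 °C; acryloyl chloride, −78 to 0 °C
Reagents that add atoms: acryloyl chloride, C=CC(=O)Cl
Why: N-Acylation of the bromomagnesium amide of the oxazolidinone with an acid chloride; the magnesium salt and the low temperature should keep the acrylamide from polymerising, and no stereocentre is formed.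

Step 2
Reactants: 3 (4S)-3-acryloyl-4-benzyl-1,3-oxazolidin-2-one; 4 propyne; 5 ethene
Product: 7 (4S)-4-benzyl-3-[(1R)-4-methylcyclohex-3-ene-1-carbonyl]-1,3-oxazolidin-2-one, via isoprene 6 (not isolated)
Conditions: 4 (excess), 5 (3 bar), second-generation Grubbs catalyst RuCl2(H2IMes)(PCy3)(=CHPh) (1 mol %), CH2Cl2, 40 °C, pressure tube; cool to −78 °C, release ethene; cannulate into 3, Et2AlCl (1.4 equiv), CH2Cl2, −78 °C
Reagents that add atoms: none
Why: The ruthenium methylidene adds to propyne and the resulting vinylcarbene is cleaved by ethene (cross-enyne metathesis), which joins C4 to the methylene C5 and C3 to the methylene C2 and gives isoprene 6; 6 then adds in a concerted [4+2] cycloaddition across the acryloyl C=C of the aluminium chelate of 3, which forms C1–C2 and C5–C6. The closest known reaction type is the ethene–alkyne cross-metathesis to 2-substituted butadienes, telescoped into the Lewis-acid Diels–Alder reaction of an N-acryloyl oxazolidinone with isoprene. Ring A is closed in the intermolecular suprafacial [4π+2π] mode, and its C3=C4 double bond arises from the central bond of the diene. C1 is controlled by the auxiliary: in the s-cis chelate the benzyl group of the oxazolidinone covers the re face of the acryloyl α-carbon, so the diene should add to the si face and give 1R. The step needs "para" regioselectivity (methyl on C4, acyl on C1), which the large LUMO coefficient at the β-carbon of the chelated dienophile and the larger HOMO coefficient at C5 of isoprene should secure, and it needs the volatile diene to be consumed in the flask, for which the excess of 4 and 5 and the fast cycloaddition at −78 °C provide.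

Step 3
Reactants: 7 (4S)-4-benzyl-3-[(1R)-4-methylcyclohex-3-ene-1-carbonyl]-1,3-oxazolidin-2-one
Product: 8 (1R)-N-methoxy-N,4-dimethylcyclohex-3-ene-1-carboxamide
Conditions: MeONHMe·HCl, AlMe3, CH2Cl2, −20 to 0 °C
Reagents that add atoms: N,O-dimethylhydroxylamine hydrochloride, CNOC.Cl
Why: Aluminium-amide transamination of the N-acyl oxazolidinone to the N-methoxy-N-methylamide (Weinreb amide) should cleave the exocyclic C–N bond under non-epimerising conditions, so that C1 stays R and the auxiliary 1 is recovered.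

Step 4
Reactants: 8 (1R)-N-methoxy-N,4-dimethylcyclohex-3-ene-1-carboxamide
Product: 9 1-[(1R)-4-methylcyclohex-3-en-1-yl]prop-2-en-1-one
Conditions: CH2=CHMgBr, THF, −20 to 0 °C; inverse quench into cold aq. HCl
Reagents that add atoms: vinylmagnesium bromide, C=C[Mg]Br
Why: Weinreb ketone synthesis, in which the chelated tetrahedral adduct of the Grignard addition should prevent a second addition and the cold acidic quench should keep the released amine from adding to the enone; C1 is not touched.

Step 5
Reactants: 10 (S)-citronellyl bromide, (6S)-8-bromo-2,6-dimethyloct-2-ene; 11 (2S)-3-bromo-2-methylpropan-1-ol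
Product: 14 (2R,6R)-2,6,10-trimethylundec-9-en-1-ol, via (S)-citronellylmagnesium bromide 12 (not isolated), via chloromagnesium 3-bromo-2-methylpropanolate 13 (not isolated)
Conditions: 10, Mg, THF, 45 °C; 11, MeMgCl, THF, −20 °C; combine, Li2CuCl4 (3 mol %), −20 to 20 °C; aq. NH4Cl
Reagents that add atoms: none
Why: Copper-catalysed sp3–sp3 cross-coupling of a primary Grignard reagent with a primary alkyl bromide whose hydroxyl group is masked as the magnesium alkoxide; both stereocentres are carried in from 10 and 11 and neither takes part in the bond formation.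

Step 6
Reactants: 14 (2R,6R)-2,6,10-trimethylundec-9-en-1-ol
Product: 15 (2R,6S)-2,6,10-trimethylundecan-1-ol
Conditions: H2 (1 atm), Pd/C, EtOAc, 20 °C
Reagents that add atoms: none
Why: Heterogeneous catalytic hydrogenation of the trisubstituted alkene, the only reducible group, should leave both stereocentres unchanged (the descriptor at C6 changes from R to S only because the ligand priorities change).

Step 7
Reactants: 15 (2R,6S)-2,6,10-trimethylundecan-1-ol
Product: 16 (2R,6S)-2,6,10-trimethylundecanal
Conditions: TEMPO (10 mol %), PhI(OAc)2, CH2Cl2, 20 °C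
Reagents that add atoms: none
Why: Oxoammonium (TEMPO) oxidation of the primary alcohol stops at the aldehyde and is mild enough that the α-methyl centre should not epimerise if 16 is used at once.

Step 8
Reactants: 17 (R)-citronellyl bromide, (6R)-8-bromo-2,6-dimethyloct-2-ene; 16 (2R,6S)-2,6,10-trimethylundecanal
Product: 19 (6R,10R,14S)-2,6,10,14,18-pentamethylnonadec-2-en-9-ol (both C9 epimers), via (R)-citronellylmagnesium bromide 18 (not isolated)
Conditions: 17, Mg, THF, 45 °C; 16, THF, −78 °C; aq. NH4Cl
Reagents that add atoms: none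
Why: Grignard addition to the aldehyde at low temperature; the new carbinol centre forms without control, which is harmless because it is oxidised to the ketone in step 15.

Step 9
Reactants: 19 (6R,10R,14S)-2,6,10,14,18-pentamethylnonadec-2-en-9-ol
Product: 20 tert-butyl(dimethyl){[(6R,10R,14S)-2,6,10,14,18-pentamethylnonadec-2-en-9-yl]oxy}silane
Conditions: TBSOTf, 2,6-lutidine, CH2Cl2, −78 to 0 °C
Reagents that add atoms: tert-butyldimethylsilyl trifluoromethanesulfonate, CC(C)(C)[Si](C)(C)OS(=O)(=O)C(F)(F)F
Why: Silylation of the hindered secondary alcohol with the silyl triflate and a non-nucleophilic base protects it against the organometallic steps that follow.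

Step 10
Reactants: 20 tert-butyl(dimethyl){[(6R,10R,14S)-2,6,10,14,18-pentamethylnonadec-2-en-9-yl]oxy}silane
Product: 22 (4R,8R,12S)-7-[(tert-butyldimethylsilyl)oxy]-4,8,12,16-tetramethylheptadecan-1-ol, via silyloxy aldehyde 21 (not isolated)
Conditions: O3, CH2Cl2/MeOH, −78 °C; NaBH4, −78 to 20 °C
Reagents that add atoms: ozone, [O-][O+]=O
Why: Ozonolysis of the only alkene with reductive work-up should give the primary alcohol and remove the isopropylidene carbons as propan-2-ol; the silyl ether and the stereocentres are inert.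

Step 11
Reactants: 22 (4R,8R,12S)-7-[(tert-butyldimethylsilyl)oxy]-4,8,12,16-tetramethylheptadecan-1-ol
Product: 23 {[(4S,8R,12S)-1-bromo-4,8,12,16-tetramethylheptadecan-7-yl]oxy}(tert-butyl)dimethylsilane
Conditions: CBr4, PPh3, CH2Cl2, 0 °C
Reagents that add atoms: tetrabromomethane, BrC(Br)(Br)Br
Why: Appel reaction, in which the alkoxyphosphonium ion of the primary alcohol is displaced by bromide under neutral conditions that the secondary silyl ether should survive.

Step 12
Reactants: 23 {[(4S,8R,12S)-1-bromo-4,8,12,16-tetramethylheptadecan-7-yl]oxy}(tert-butyl)dimethylsilane; 4 propyne; 9 1-[(1R)-4-methylcyclohex-3-en-1-yl]prop-2-en-1-one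
Product: 27 (4Z,9R,13R,17S)-12-[(tert-butyldimethylsilyl)oxy]-5,9,13,17,21-pentamethyl-1-[(1R)-4-methylcyclohex-3-en-1-yl]docos-4-en-1-one, via alkylmagnesium bromide 24 (not isolated), via alkylcopper 25 (not isolated), via (Z)-alkenylcopper 26 (not isolated)
Conditions: 23, Mg, Et2O, 35 °C; CuBr·SMe2, Et2O/Me2S, −45 °C; 4, −25 °C; 9, −78 to −30 °C; aq. NH4Cl
Reagents that add atoms: none
Why: Syn-carbocupration of propyne by the primary alkylcopper places the chain and the copper cis, so that conjugate addition of the alkenylcopper to enone 9 with retention at the metal-bearing carbon should give the 4Z-alkene; the enolate forms on the chain side of the ketone, so ring carbon C1 is not touched.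

Step 13
Reactants: 27 (4Z,9R,13R,17S)-12-[(tert-butyldimethylsilyl)oxy]-5,9,13,17,21-pentamethyl-1-[(1R)-4-methylcyclohex-3-en-1-yl]docos-4-en-1-one
Product: 28 tert-butyl(dimethyl){[(5Z,10R,14R,18S)-6,10,14,18,22-pentamethyl-2-[(1R)-4-methylcyclohex-3-en-1-yl]tricosa-1,5-dien-13-yl]oxy}silane
Conditions: Zn, CH2Br2, TiCl4, THF/CH2Cl2, 0 to 20 °C
Reagents that add atoms: dibromomethane, BrCBr
Why: Carbonyl methylenation with the non-basic geminal dizinc reagent activated by TiCl4 should convert the ketone into the 1,1-disubstituted alkene without enolisation, so that the α-stereocentre C1 of ring A is kept.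

Step 14
Reactants: 28 tert-butyl(dimethyl){[(5Z,10R,14R,18S)-6,10,14,18,22-pentamethyl-2-[(1R)-4-methylcyclohex-3-en-1-yl]tricosa-1,5-dien-13-yl]oxy}silane
Product: 29 (5Z,10R,14R,18S)-6,10,14,18,22-pentamethyl-2-[(1R)-4-methylcyclohex-3-en-1-yl]tricosa-1,5-dien-13-ol
Conditions: TBAF, THF, 50 °C
Reagents that add atoms: none
Why: Fluoride-mediated cleavage of the silyl ether, driven by the Si–F bond, should leave the three alkenes and all stereocentres untouched.

Step 15
Reactants: 29 (5Z,10R,14R,18S)-6,10,14,18,22-pentamethyl-2-[(1R)-4-methylcyclohex-3-en-1-yl]tricosa-1,5-dien-13-ol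
Product: 30 (5Z,10R,14R,18S)-6,10,14,18,22-pentamethyl-2-[(1R)-4-methylcyclohex-3-en-1-yl]tricosa-1,5-dien-13-one
Conditions: Dess–Martin periodinane, CH2Cl2, 0 to 20 °C
Reagents that add atoms: none
Why: Dess–Martin oxidation of the secondary alcohol converges both carbinol epimers on the ketone under mild conditions that should not epimerise the adjacent methyl-bearing centre C14.

**Compound list**

1 | (4S)-4-benzyl-1,3-oxazolidin-2-one | O=C1OC[C@H](Cc2ccccc2)N1 | starting material
2 | N-bromomagnesio-(4S)-4-benzyl-1,3-oxazolidin-2-one | O=C1OC[C@H](Cc2ccccc2)N1[Mg]Br | intermediate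
3 | (4S)-3-acryloyl-4-benzyl-1,3-oxazolidin-2-one | C=CC(=O)N1[C@@H](Cc2ccccc2)COC1=O | intermediate
4 | propyne | CC#C | starting material
5 | ethene | C=C | starting material
6 | isoprene (2-methylbuta-1,3-diene) | C=CC(C)=C | intermediate
7 | (4S)-4-benzyl-3-[(1R)-4-methylcyclohex-3-ene-1-carbonyl]-1,3-oxazolidin-2-one | CC1=CC[C@@H](CC1)C(=O)N1[C@@H](Cc2ccccc2)COC1=O | intermediate
8 | (1R)-N-methoxy-N,4-dimethylcyclohex-3-ene-1-carboxamide | CC1=CC[C@@H](CC1)C(=O)N(C)OC | intermediate
9 | 1-[(1R)-4-methylcyclohex-3-en-1-yl]prop-2-en-1-one | CC1=CC[C@@H](CC1)C(=O)C=C | intermediate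
10 | (S)-citronellyl bromide, (6S)-8-bromo-2,6-dimethyloct-2-ene | BrCC[C@@H](C)CCC=C(C)C | starting material
11 | (2S)-3-bromo-2-methylpropan-1-ol | OC[C@H](C)CBr | starting material
12 | (S)-citronellylmagnesium bromide | Br[Mg]CC[C@@H](C)CCC=C(C)C | intermediate
13 | chloromagnesium (2S)-3-bromo-2-methylpropan-1-olate | Cl[Mg]OC[C@H](C)CBr | intermediate
14 | (2R,6R)-2,6,10-trimethylundec-9-en-1-ol | OC[C@H](C)CCC[C@@H](C)CCC=C(C)C | intermediate
15 | (2R,6S)-2,6,10-trimethylundecan-1-ol | OC[C@H](C)CCC[C@@H](C)CCCC(C)C | intermediate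
16 | (2R,6S)-2,6,10-trimethylundecanal | O=C[C@H](C)CCC[C@@H](C)CCCC(C)C | intermediate
17 | (R)-citronellyl bromide, (6R)-8-bromo-2,6-dimethyloct-2-ene | BrCC[C@H](C)CCC=C(C)C | starting material
18 | (R)-citronellylmagnesium bromide | Br[Mg]CC[C@H](C)CCC=C(C)C | intermediate
19 | (6R,10R,14S)-2,6,10,14,18-pentamethylnonadec-2-en-9-ol (both C9 epimers) | CC(C)=CCC[C@@H](C)CCC(O)[C@H](C)CCC[C@@H](C)CCCC(C)C | intermediate
20 | tert-butyl(dimethyl){[(6R,10R,14S)-2,6,10,14,18-pentamethylnonadec-2-en-9-yl]oxy}silane | CC(C)=CCC[C@@H](C)CCC(O[Si](C)(C)C(C)(C)C)[C@H](C)CCC[C@@H](C)CCCC(C)C | intermediate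
21 | (4S,8R,12S)-7-[(tert-butyldimethylsilyl)oxy]-4,8,12,16-tetramethylheptadecanal | O=CCC[C@@H](C)CCC(O[Si](C)(C)C(C)(C)C)[C@H](C)CCC[C@@H](C)CCCC(C)C | intermediate
22 | (4R,8R,12S)-7-[(tert-butyldimethylsilyl)oxy]-4,8,12,16-tetramethylheptadecan-1-ol | OCCC[C@@H](C)CCC(O[Si](C)(C)C(C)(C)C)[C@H](C)CCC[C@@H](C)CCCC(C)C | intermediate
23 | {[(4S,8R,12S)-1-bromo-4,8,12,16-tetramethylheptadecan-7-yl]oxy}(tert-butyl)dimethylsilane | BrCCC[C@@H](C)CCC(O[Si](C)(C)C(C)(C)C)[C@H](C)CCC[C@@H](C)CCCC(C)C | intermediate
24 | Grignard reagent of 23 (alkylmagnesium bromide) | Br[Mg]CCC[C@@H](C)CCC(O[Si](C)(C)C(C)(C)C)[C@H](C)CCC[C@@H](C)CCCC(C)C | intermediate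
25 | alkylcopper from 24 | [Cu]CCC[C@@H](C)CCC(O[Si](C)(C)C(C)(C)C)[C@H](C)CCC[C@@H](C)CCCC(C)C | intermediate
26 | (Z)-2-methylalk-1-enylcopper from 25 and propyne | [Cu]/C=C(/C)CCC[C@@H](C)CCC(O[Si](C)(C)C(C)(C)C)[C@H](C)CCC[C@@H](C)CCCC(C)C | intermediate
27 | (4Z,9R,13R,17S)-12-[(tert-butyldimethylsilyl)oxy]-5,9,13,17,21-pentamethyl-1-[(1R)-4-methylcyclohex-3-en-1-yl]docos-4-en-1-one | CC1=CC[C@@H](CC1)C(=O)CC/C=C(/C)CCC[C@@H](C)CCC(O[Si](C)(C)C(C)(C)C)[C@H](C)CCC[C@@H](C)CCCC(C)C | intermediate
28 | tert-butyl(dimethyl){[(5Z,10R,14R,18S)-6,10,14,18,22-pentamethyl-2-[(1R)-4-methylcyclohex-3-en-1-yl]tricosa-1,5-dien-13-yl]oxy}silane | C=C(CC/C=C(/C)CCC[C@@H](C)CCC(O[Si](C)(C)C(C)(C)C)[C@H](C)CCC[C@@H](C)CCCC(C)C)[C@H]1CC=C(C)CC1 | intermediate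
29 | (5Z,10R,14R,18S)-6,10,14,18,22-pentamethyl-2-[(1R)-4-methylcyclohex-3-en-1-yl]tricosa-1,5-dien-13-ol | C=C(CC/C=C(/C)CCC[C@@H](C)CCC(O)[C@H](C)CCC[C@@H](C)CCCC(C)C)[C@H]1CC=C(C)CC1 | intermediate
30 | (5Z,10R,14R,18S)-6,10,14,18,22-pentamethyl-2-[(1R)-4-methylcyclohex-3-en-1-yl]tricosa-1,5-dien-13-one | C=C(CC/C=C(/C)CCC[C@@H](C)CCC(=O)[C@H](C)CCC[C@@H](C)CCCC(C)C)[C@H]1CC=C(C)CC1 | target

**Step count.** Total: 15 steps. Longest linear sequence: 11 steps (steps 5 to 15).

**Steps most likely to fail**

Step 2. The ruthenium and phosphine species carried over from the metathesis may tie up the aluminium Lewis acid, or the volatile diene may be lost when the ethene pressure is released, so that the cycloaddition stalls or runs uncatalysed with poor facial selectivity. The fallback sets out from 1 and comes back at 7. The salt 2, made as in step 1, would be acylated with 5-methylhex-5-enoyl chloride to give (4S)-4-benzyl-3-(5-methylhex-5-enoyl)-1,3-oxazolidin-2-one F1. Deprotonation with NaN(SiMe3)2 in THF at −78 °C and alkylation of the Z-enolate with allyl iodide on the face away from the benzyl group should give (4S)-4-benzyl-3-[(2R)-5-methyl-2-(prop-2-en-1-yl)hex-5-enoyl]-1,3-oxazolidin-2-one F2. Ring-closing metathesis of F2 with second-generation Grubbs catalyst RuCl2(H2IMes)(PCy3)(=CHPh) in CH2Cl2 at 40 °C should then close C3=C4 and give 7.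

Step 12. The conjugate addition of the thermally sensitive alkenylcopper 26 to the vinyl ketone 9 may be slow, so that protonation of 26, 1,2-addition and oligomerisation of 9 compete. The fallback sets out from 23 and 8 and comes back at 27. The alkenylcopper 26, made from 23 as in step 12, would be trapped with oxirane to give (3Z,8R,12R,16S)-11-[(tert-butyldimethylsilyl)oxy]-4,8,12,16,20-pentamethylhenicos-3-en-1-ol F3. Iodination with I2, PPh3 and imidazole should give {[(3Z,8R,12R,16S)-1-iodo-4,8,12,16,20-pentamethylhenicos-3-en-11-yl]oxy}(tert-butyl)dimethylsilane F4. Iodine–lithium exchange with t-BuLi in Et2O/pentane at −78 °C would give the homoallyllithium reagent F5, which is added to the Weinreb amide 8 to give 27.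

Step 13. Enolisation of the α-branched ketone by the organometallic methylenating species may compete with addition, which would epimerise ring carbon C1 or return ketone, and the Lewis acid may attack the silyl ether or the 1,5-diene. The fallback sets out from 27 and comes back at 28. Addition of Me3SiCH2Li in the presence of CeCl3 (THF, −78 °C) should give 13-[(tert-butyldimethylsilyl)oxy]-6,10,14,18,22-pentamethyl-2-[(1R)-4-methylcyclohex-3-en-1-yl]-1-(trimethylsilyl)tricos-5-en-2-ol F6 (5Z,10R,14R,18S; both C2 epimers). Syn-elimination with KH in THF at 20 °C (Peterson olefination) would give 28.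

Further compounds
F1 | step 2 | (4S)-4-benzyl-3-(5-methylhex-5-enoyl)-1,3-oxazolidin-2-one | CC(=C)CCCC(=O)N1[C@@H](Cc2ccccc2)COC1=O
F2 | step 2 | (4S)-4-benzyl-3-[(2R)-5-methyl-2-(prop-2-en-1-yl)hex-5-enoyl]-1,3-oxazolidin-2-one | C=CC[C@@H](CCC(C)=C)C(=O)N1[C@@H](Cc2ccccc2)COC1=O
F3 | step 12 | (3Z,8R,12R,16S)-11-[(tert-butyldimethylsilyl)oxy]-4,8,12,16,20-pentamethylhenicos-3-en-1-ol | OCC/C=C(/C)CCC[C@@H](C)CCC(O[Si](C)(C)C(C)(C)C)[C@H](C)CCC[C@@H](C)CCCC(C)C
F4 | step 12 | {[(3Z,8R,12R,16S)-1-iodo-4,8,12,16,20-pentamethylhenicos-3-en-11-yl]oxy}(tert-butyl)dimethylsilane | ICC/C=C(/C)CCC[C@@H](C)CCC(O[Si](C)(C)C(C)(C)C)[C@H](C)CCC[C@@H](C)CCCC(C)C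
F5 | step 12 | homoallyllithium reagent from F4 | [Li]CC/C=C(/C)CCC[C@@H](C)CCC(O[Si](C)(C)C(C)(C)C)[C@H](C)CCC[C@@H](C)CCCC(C)C
F6 | step 13 | 13-[(tert-butyldimethylsilyl)oxy]-6,10,14,18,22-pentamethyl-2-[(1R)-4-methylcyclohex-3-en-1-yl]-1-(trimethylsilyl)tricos-5-en-2-ol | C[Si](C)(C)CC(O)(CC/C=C(/C)CCC[C@@H](C)CCC(O[Si](C)(C)C(C)(C)C)[C@H](C)CCC[C@@H](C)CCCC(C)C)[C@H]1CC=C(C)CC1
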